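## The problem

Compound 19 is an achiral 1,4-benzoquinone in which, numbering the ring C1 (carbonyl), C2 (free hydroxyl), C3 (n-docosyl), C4 (carbonyl), C5 (methoxy) and C6 (hydrogen), no two ring positions are equivalent. There is one ring and no stereocentre, so the task is purely regiochemical: four oxygens must be placed in a fixed relation to the chain, and the C2 and C5 oxygens must end up as a free hydroxyl and a methyl ether respectively. The unbranched C22 chain is joined to the ring by a single bond at C3 and is most cheaply drawn from a C22 electrophile, but it makes every intermediate waxy and sparingly soluble in polar or aqueous media. The fragile functions all belong to the finished ring: the C5 methoxy enone is a vinylogous ester that hydroxide, alkoxide or acidic alcohols can hydrolyse or exchange, the C2 hydroxy enone is a vinylogous acid, and the quinone is an oxidant and a Michael acceptor. The quinone should therefore be unveiled in the last step and the ring assembled at the arene oxidation level. A short ring construction is possible because of the 1,3,5 relation of the C1 oxygen, the C3 chain and the C5 methoxyl. C5(OMe)–C6(H) is a two-carbon unit oxygenated at one end only, the imprint of an ynol ether, while C1, C4, C3 and C2, with the chain on C3, are the carbonyl carbon, the α-carbon, the substituted carbon and the methylene terminus of a vinylketene that a 3-alkylcyclobutenone releases on heating. The two remaining oxygens, at C4 (para to the C1 oxygen) and at C2, can then be added by oxidations whose site the C5 methoxy group dictates.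

## Retrosynthesis

**19 from 17 (through 18).** The last disconnection cuts only the three O–acetyl bonds of triacetate 17 and changes the oxidation level by two electrons. Deacetylation is placed at the arene stage, as hydroxyquinol 18, because there the C5 methoxyl is an ordinary aryl ether; the alternative of hydrolysing a protected hydroxyquinone would expose the vinylogous ester to the hydrolysis medium. The forward step must free three phenols without touching the methyl ether and then oxidise under neutral conditions.

**17 from 16.** The C2–O bond is cut, leading back to 2-docosyl-6-methoxy-1,4-benzoquinone 16 and acetic anhydride (Thiele–Winter acetoxylation). Of the two ring CH positions of 16, only the one next to the docosyl carbon is electrophilic, because the other is the electron-rich α-carbon of the methoxy enone. The cut therefore removes an oxygen whose position the substrate itself controls, and leaves a quinone with one oxygen substituent fewer.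

**16 from 15.** The C4–O bond is cut, giving 3-docosyl-5-methoxyphenol 15. The forward reaction is a para-selective phenol-to-quinone oxidation with K2[ON(SO3)2]. It is preferred to a longer formylation–Dakin or azo-coupling sequence because the para position is free and flanked by two donors. Compound 15 has no quinone and only two oxygens.

**15 from 7 and 10 (key disconnection).** Three ring bonds are cut: C1–C6, C4–C5 and C1–C2. This divides the benzene ring into 3-docosylcyclobut-2-en-1-one 7 (C1, C4, C3, C2 and the chain) and methoxyethyne 10 (C5 and C6). The neighbouring cut, attaching the chain to a preformed resorcinol ether, would leave two identical oxygens to be differentiated afterwards. Here the free hydroxyl comes from the ketene carbonyl and the methyl ether from the alkyne, so they are distinct from the outset. The forward reaction must deliver only the 1,3,5 pattern, which the polarity of the two partners ensures.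

**7 from 6, and 6 from 3 and 4 (through 5).** The two C–Cl bonds of 4,4-dichloro-3-docosylcyclobut-2-en-1-one 6 are cut reductively. Then the two ring bonds formed by [2+2] cycloaddition of dichloroketene 5 (from trichloroacetyl chloride 4) to tetracos-1-yne 3 are cut. Dichloroketene is chosen over ketene itself because it adds to unactivated alkynes. The precursor is a plain terminal alkyne.

**3 from 1 and 2.** The C(sp3)–C(sp) bond is cut to 1-bromodocosane 1 and lithium acetylide ethylenediamine complex 2, a displacement on a primary bromide.

**10 from 8 (through 9).** Methoxyethyne 10 is traced to chloroacetaldehyde dimethyl acetal 8 by double elimination, with sodium methoxyacetylide 9 as the form in which the alkyne survives the base.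

## Roads not taken

**Alternative 1: biomimetic tetraketide cyclisation.**
- Cut: the ring bond that becomes C2–C3, within a linear 3,5,7-trioxo acid.
- Forward: triacetic acid lactone A1 would be acylated at its methyl group with a C23 acyl donor to give pyranone A2. Aqueous hydroxide would open A2, and intramolecular aldol condensation with aromatisation would give 6-docosyl-2,4-dihydroxybenzoic acid A3.
- Merits: cheap reagents, no volatile or unstable alkyne, polar intermediates that crystallise, and a 1,3,5 pattern that follows from the polyketide chain. In operational simplicity this road is better than the chosen one.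
- Weak points: Claisen-type closure and relactonisation compete with the aldol mode. A3 must then be decarboxylated to 5-docosylresorcinol A4, whose two hydroxyls are equivalent, so monomethylation to 15 is statistical and competes with dimethylation. The same three oxidation steps still follow.
- Comparison: the chosen plan sets against the easier handling a ring construction that differentiates hydroxyl from methoxyl as it forms, and at least two fewer steps after ring formation.

**Alternative 2: malonate–enone annulation.**
- Cut: C3–C4 and C5–C6.
- Forward: Michael addition of dimethyl malonate A6 to (E)-hexacos-3-en-2-one A5 under alkoxide base, Dieckmann closure, saponification and decarboxylation in one pot would give 5-docosylcyclohexane-1,3-dione A7.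
- Merits: each operation is classical and robust, and it scales well. In reliability of the individual ring-forming step it is at least the equal of the chosen plan.
- Weak points: A7 is two oxidation levels below an arene. Dehydrogenative aromatisation of 1,3-diones tends to give mixtures of resorcinol, monoether and diether, so the hydroxyl/methoxyl differentiation is again not secured. A5 needs a C23 aldehyde, one homologation beyond the C22 bromide. The oxidation end-game is unchanged.
- Comparison: the total length would be similar or greater. The chosen plan reaches the correct oxidation level and oxygen differentiation in a single step.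

**Alternative 3: Moore ring expansion.**
- Cut: C4–C5, closing the quinone ring directly.
- Forward: from di-tert-butyl squarate A8, addition of a docosyl organometallic and acid rearrangement would give 3-tert-butoxy-4-docosylcyclobut-3-ene-1,2-dione A9. The lithium acetylide of 10 would add to the more electrophilic carbonyl to give carbinol A10. Thermolysis would open A10 to an enynylketene that closes to 2-tert-butoxy-3-docosyl-5-methoxy-1,4-benzoquinone A11. Acid removal of the tert-butyl group would give 19.
- Merits: this is the shortest road on paper. It is the only one that sets all four oxygens and the chain regiospecifically in the ring-forming step and needs no late oxidation. In step economy and regiochemical certainty of the oxygen pattern it is better than the chosen plan.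
- Weak points: the cyclisation proceeds through a diradical, and substituents on the alkyne terminus that stabilise a radical, alkoxy among them, favour five-membered closure to an alkylidenecyclopentenedione over the quinone. The methoxy group required here is such a substituent. The regioselectivity of two successive carbonyl additions to the squarate core must also hold with a waxy organometallic, and the same unstable alkyne is still needed.
- Comparison: the chosen plan sets against the brevity a ring closure with no five- versus six-membered ambiguity, and a sequence in which every step belongs to a reaction class already established for alkyl methoxy phenols and quinones.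

Key step: step 5

Assumption: methoxyethyne is too volatile and prone to polymerisation to be bought and stored, so it is made in step 4 and used at once; compounds 1, 2, 4 and 8 are taken as commercial.

## Route

Step 1
Reactants: 1 1-bromodocosane; 2 lithium acetylide ethylenediamine complex
Product: 3 tetracos-1-yne
Conditions: LiC≡CH·H2N(CH2)2NH2 (2 equiv), DMSO/THF, 15 °C to rt
Reagents that add atoms: none
Why: SN2 alkylation of a metal acetylide by a primary bromide; the ethylenediamine complex in DMSO is the standard reagent for turning long-chain primary bromides into terminal alkynes, excess acetylide suppresses dialkylation, and THF keeps the waxy bromide in solution.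

Step 2
Reactants: 3 tetracos-1-yne; 4 trichloroacetyl chloride
Product: 6 4,4-dichloro-3-docosylcyclobut-2-en-1-one, via dichloroketene 5 (not isolated)
Conditions: Zn(Cu) couple, Et2O/DME, slow addition of 4, 25–35 °C
Reagents that add atoms: none
Why: Zn(Cu) couple dechlorinates 4 to dichloroketene 5, which adds to the terminal alkyne in a ketene–alkyne [2+2] cycloaddition; the terminal alkyne carbon bonds to the ketene carbonyl carbon so the chain sits on C3, DME complexes the ZnCl2 that would otherwise polymerise the ketene, and any allylic chlorine shift in 6 is harmless because both isomers reduce to 7.

Step 3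
Reactants: 6 4,4-dichloro-3-docosylcyclobut-2-en-1-one
Product: 7 3-docosylcyclobut-2-en-1-one
Conditions: Zn dust, AcOH, TMEDA, EtOH/THF, 0 °C to rt
Reagents that add atoms: none
Why: Zinc reductive dechlorination of an α,α-dichloroketone through zinc enolates that acetic acid protonates; TMEDA buffers ZnCl2 and acid so that the strained enone is neither isomerised nor reduced at its C=C bond.

Step 4
Reactants: 8 chloroacetaldehyde dimethyl acetal (2-chloro-1,1-dimethoxyethane)
Product: 10 methoxyethyne, via sodium methoxyacetylide 9 (not isolated)
Conditions: NaNH2 (3 equiv), liq. NH3, −33 °C; sat. aq NaCl, −70 °C; distil into toluene at −78 °C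
Reagents that add atoms: none
Why: Amide-induced double elimination (loss of methanol, then of HCl) gives the ynol ether, which excess NaNH2 holds as the acetylide 9 until cold aqueous protonation; this is the standard preparation of simple alkoxyacetylenes from chloroacetaldehyde acetals.

Step 5
Reactants: 7 3-docosylcyclobut-2-en-1-one; 10 methoxyethyne
Product: 15 3-docosyl-5-methoxyphenol, via vinylketene 11 (not isolated), via vinylcyclobutenone 12 (not isolated), via dienylketene 13 (not isolated), via cyclohexadienone 14 (not isolated)
Conditions: 10 (2–3 equiv), toluene, sealed vessel, 80 °C; then K2CO3, MeOH, rt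
Reagents that add atoms: none
Why: Danheiser benzannulation, a known reaction of 3-alkylcyclobutenones with alkoxyacetylenes. At about 80 °C cyclobutenone 7 undergoes reversible four-electron conrotatory ring opening to vinylketene 11, which the electron-rich alkyne intercepts in a [2+2] cycloaddition. The nucleophilic CH carbon of 10 attacks the electrophilic ketene carbonyl carbon (bond C1–C6) and the methoxy-bearing carbon bonds to the ketene α-carbon (bond C4–C5), so 12 carries the methoxyl on C3 of the new four-membered ring. A second four-electron ring opening gives dienylketene 13; only the isomer with the ketene and the alkenyl group cis on the central double bond can close, and the other returns to 12. Thermal six-electron disrotatory electrocyclisation of 13 closes the six-membered carbocycle by bonding the ketene carbon to the methylidene carbon (bond C1–C2), and enolisation of 14 gives the phenol. No stereocentre remains: the one in 12 is racemic and is destroyed on ring opening. The selectivity required is regiochemical (methoxyl meta to the new hydroxyl, both meta to the chain) and follows from the polarisation of the ynol ether and the ketene; the methyl ether, unlike an ethyl ether, has no retro-ene path to a ketene at this temperature. The basic methanolysis at the end returns to 15 any product phenol that has been acylated by vinylketene.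

Step 6
Reactants: 15 3-docosyl-5-methoxyphenol
Product: 16 2-docosyl-6-methoxycyclohexa-2,5-diene-1,4-dione (2-docosyl-6-methoxy-1,4-benzoquinone)
Conditions: K2[ON(SO3)2] (2.5 equiv), aq KH2PO4, methyltrioctylammonium chloride (cat.), CH2Cl2/H2O, rt
Reagents that add atoms: dipotassium nitrosodisulfonate K2[ON(SO3)2] (Fremy's salt), [K+].[K+].[O]N(S(=O)(=O)[O-])S(=O)(=O)[O-]
Why: Teuber oxidation: one nitrosodisulfonate radical abstracts the phenolic hydrogen, a second couples through oxygen at the free para carbon of the phenoxyl radical, and loss of imidodisulfonate gives the p-quinone; with the para position unsubstituted the para-quinone is the normal outcome for 3-alkyl-5-alkoxyphenols, and the phase-transfer salt carries the radical dianion to the lipophilic substrate.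

Step 7
Reactants: 16 2-docosyl-6-methoxy-1,4-benzoquinone
Product: 17 3-docosyl-5-methoxybenzene-1,2,4-triyl triacetate
Conditions: Ac2O, conc. H2SO4 (cat.), 40 °C
Reagents that add atoms: acetic anhydride, CC(=O)OC(C)=O
Why: Thiele–Winter acetoxylation: acid-activated conjugate addition of acetate to the quinone, enolisation to the acetoxyhydroquinone and peracetylation. The methoxy group makes its own double bond a vinylogous ester whose CH is electron-rich, so acetate adds only to the CH next to the docosyl carbon (para to methoxyl), which becomes C2 of the target.

Step 8
Reactants: 17 3-docosyl-5-methoxybenzene-1,2,4-triyl triacetate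
Product: 19 3-docosyl-2-hydroxy-5-methoxycyclohexa-2,5-diene-1,4-dione, via triol 18 (not isolated)
Conditions: HCl, MeOH/THF, 60 °C, N2; evaporate; then FeCl3 (2 equiv), H2O/EtOAc, rt
Reagents that add atoms: none
Why: Acid-catalysed transesterification releases hydroxyquinol 18, in which the methoxyl is an ordinary aryl ether and cannot exchange; after removal of the acidic methanol, FeCl3 (trivalent iron as one-electron oxidant) dehydrogenates the para-related hydroxyls to the 2-hydroxy-1,4-quinone under neutral two-phase conditions that spare the vinylogous ester and acid.

## Compound list

1 | 1-bromodocosane | CCCCCCCCCCCCCCCCCCCCCCBr | starting material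
2 | lithium acetylide ethylenediamine complex | [Li]C#C.NCCN | starting material
3 | tetracos-1-yne | CCCCCCCCCCCCCCCCCCCCCCC#C | intermediate
4 | trichloroacetyl chloride | ClC(=O)C(Cl)(Cl)Cl | starting material
5 | dichloroketene (not isolated) | ClC(Cl)=C=O | intermediate
6 | 4,4-dichloro-3-docosylcyclobut-2-en-1-one | CCCCCCCCCCCCCCCCCCCCCCC1=CC(=O)C1(Cl)Cl | intermediate
7 | 3-docosylcyclobut-2-en-1-one | CCCCCCCCCCCCCCCCCCCCCCC1=CC(=O)C1 | intermediate
8 | chloroacetaldehyde dimethyl acetal (2-chloro-1,1-dimethoxyethane) | COC(CCl)OC | starting material
9 | sodium methoxyacetylide, NaC≡COMe (not isolated) | [Na+].[C-]#COC | intermediate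
10 | methoxyethyne | COC#C | intermediate
11 | 3-methylidenepentacos-1-en-1-one, the (1-docosylethenyl)ketene (not isolated) | CCCCCCCCCCCCCCCCCCCCCCC(=C)C=C=O | intermediate
12 | racemic 3-methoxy-4-(tetracos-1-en-2-yl)cyclobut-2-en-1-one (not isolated) | CCCCCCCCCCCCCCCCCCCCCCC(=C)C1C(OC)=CC1=O | intermediate
13 | (3E)-3-methoxy-5-methylideneheptacosa-1,3-dien-1-one, ketene and alkenyl group cis (not isolated) | CCCCCCCCCCCCCCCCCCCCCCC(=C)/C=C(OC)\C=C=O | intermediate
14 | 5-docosyl-3-methoxycyclohexa-2,4-dien-1-one (not isolated) | CCCCCCCCCCCCCCCCCCCCCCC1=CC(OC)=CC(=O)C1 | intermediate
15 | 3-docosyl-5-methoxyphenol | CCCCCCCCCCCCCCCCCCCCCCc1cc(O)cc(OC)c1 | intermediate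
16 | 2-docosyl-6-methoxycyclohexa-2,5-diene-1,4-dione | CCCCCCCCCCCCCCCCCCCCCCC1=CC(=O)C=C(OC)C1=O | intermediate
17 | 3-docosyl-5-methoxybenzene-1,2,4-triyl triacetate | CCCCCCCCCCCCCCCCCCCCCCc1c(OC(C)=O)c(OC(C)=O)cc(OC)c1OC(C)=O | intermediate
18 | 3-docosyl-5-methoxybenzene-1,2,4-triol (not isolated) | CCCCCCCCCCCCCCCCCCCCCCc1c(O)c(O)cc(OC)c1O | intermediate
19 | 3-docosyl-2-hydroxy-5-methoxycyclohexa-2,5-diene-1,4-dione (CNP0107063.0) | CCCCCCCCCCCCCCCCCCCCCCC1=C(O)C(=O)C=C(OC)C1=O | target

## Step count and risks

Total: 8 steps. Longest linear sequence: 7 steps (steps 1, 2, 3, 5, 6, 7, 8 from 1-bromodocosane); step 4 is a one-step branch that supplies the alkyne.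

**Step 5 (key step).** The most likely failure is diversion of the vinylketene away from the [2+2] with the alkyne: O-acylation of the product phenol by a second vinylketene, or ketene dimerisation. Both become worse if the volatile alkyne escapes from solution or oligomerises before it is intercepted, and the basic methanolysis repairs only the first. Fallback: give up the annulation and attach the chain to a preformed resorcinol ring. Setting out from 1, magnesium in THF would give docosylmagnesium bromide F1. Kumada coupling of F1 with 1-bromo-3,5-dimethoxybenzene under NiCl2(dppp) catalysis would give 1-docosyl-3,5-dimethoxybenzene F2. One methyl group would then be removed with NaSEt in DMF at reflux, where the phenoxide formed protects the second ether, and the route is rejoined at 15.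

**Step 2.** The likely failure is polymerisation of dichloroketene outrunning the cycloaddition, because the waxy C24 alkyne is only sparingly soluble in ether and the ZnCl2 formed catalyses ketene decomposition. Fallback: a keteniminium [2+2] cycloaddition in a chlorinated solvent. Setting out from 3, N,N-dimethylacetamide, Tf2O and 2,4,6-collidine in 1,2-dichloroethane at reflux would give N-(3-docosylcyclobut-2-en-1-ylidene)-N-methylmethanaminium trifluoromethanesulfonate F3. Aqueous NaHCO3 would hydrolyse F3 to the cyclobutenone, rejoining the route at 7 and bypassing 6.

**Step 6.** The likely failure is slow transfer of the water-bound radical to the lipophilic phenol, so that the reagent decays in the aqueous phase and the phenoxyl radical, short of a second oxidant radical, couples with itself. Fallback: a two-electron oxidation in homogeneous organic solution through a ketal. Setting out from 15, PhI(OAc)2 (2 equiv) in MeOH/CH2Cl2 would give 3-docosyl-4,4,5-trimethoxycyclohexa-2,5-dien-1-one F4. Dilute aqueous acid in acetone would then hydrolyse the ketal, rejoining the route at 16.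

**Step 7.** The likely failure is incomplete acetoxylation because the quinone dissolves poorly in acetic anhydride, together with acid-induced exchange of the vinylogous methyl ester on prolonged warming. Fallback: introduce the C2 oxygen by nucleophilic epoxidation instead of acetate addition. Setting out from 16, H2O2 and Na2CO3 in THF/H2O at 0 °C would attack the more electron-poor, docosyl-substituted double bond and give racemic 1-docosyl-3-methoxy-7-oxabicyclo[4.1.0]hept-3-ene-2,5-dione F5. H2SO4 in AcOH would then isomerise the epoxy dione to the hydroxyquinone, rejoining the route at 19 and bypassing 17 and 18.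

## Further compounds

F1 | step 5 | docosylmagnesium bromide | CCCCCCCCCCCCCCCCCCCCCC[Mg]Br
F2 | step 5 | 1-docosyl-3,5-dimethoxybenzene | CCCCCCCCCCCCCCCCCCCCCCc1cc(OC)cc(OC)c1
F3 | step 2 | N-(3-docosylcyclobut-2-en-1-ylidene)-N-methylmethanaminium trifluoromethanesulfonate | CCCCCCCCCCCCCCCCCCCCCCC1=CC(=[N+](C)C)C1.[O-]S(=O)(=O)C(F)(F)F
F4 | step 6 | 3-docosyl-4,4,5-trimethoxycyclohexa-2,5-dien-1-one | CCCCCCCCCCCCCCCCCCCCCCC1=CC(=O)C=C(OC)C1(OC)OC
F5 | step 7 | racemic 1-docosyl-3-methoxy-7-oxabicyclo[4.1.0]hept-3-ene-2,5-dione | CCCCCCCCCCCCCCCCCCCCCCC12OC1C(=O)C=C(OC)C2=O
A1 | alternative 1 | triacetic acid lactone (4-hydroxy-6-methyl-2H-pyran-2-one) | CC1=CC(O)=CC(=O)O1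
A2 | alternative 1 | 4-hydroxy-6-(2-oxotetracosyl)-2H-pyran-2-one | CCCCCCCCCCCCCCCCCCCCCCC(=O)CC1=CC(O)=CC(=O)O1
A3 | alternative 1 | 6-docosyl-2,4-dihydroxybenzoic acid | CCCCCCCCCCCCCCCCCCCCCCc1cc(O)cc(O)c1C(=O)O
A4 | alternative 1 | 5-docosylbenzene-1,3-diol (5-docosylresorcinol) | CCCCCCCCCCCCCCCCCCCCCCc1cc(O)cc(O)c1
A5 | alternative 2 | (E)-hexacos-3-en-2-one | CCCCCCCCCCCCCCCCCCCCCC/C=C/C(C)=O
A6 | alternative 2 | dimethyl malonate | COC(=O)CC(=O)OC
A7 | alternative 2 | 5-docosylcyclohexane-1,3-dione | CCCCCCCCCCCCCCCCCCCCCCC1CC(=O)CC(=O)C1
A8 | alternative 3 | di-tert-butyl squarate (3,4-di-tert-butoxycyclobut-3-ene-1,2-dione) | CC(C)(C)OC1=C(OC(C)(C)C)C(=O)C1=O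
A9 | alternative 3 | 3-tert-butoxy-4-docosylcyclobut-3-ene-1,2-dione | CCCCCCCCCCCCCCCCCCCCCCC1=C(OC(C)(C)C)C(=O)C1=O
A10 | alternative 3 | racemic 3-tert-butoxy-2-docosyl-4-hydroxy-4-(methoxyethynyl)cyclobut-2-en-1-one | CCCCCCCCCCCCCCCCCCCCCCC1=C(OC(C)(C)C)C(O)(C#COC)C1=O
A11 | alternative 3 | 2-tert-butoxy-3-docosyl-5-methoxy-1,4-benzoquinone | CCCCCCCCCCCCCCCCCCCCCCC1=C(OC(C)(C)C)C(=O)C=C(OC)C1=O
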